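## Retrosynthetic overview

1. Last, the C-3′ bromine of a 3′-bromoflav-2-ene is exchanged for hydrogen; it is the remnant of the CBr2 unit that carries the ring expansion, and it makes the pyrylium ion more electrophilic.
2. Key union: C-1–C-4′, C-5–C-10 and C-4–O are formed in one operation from (+)-germacrene A and the gem-dibromocyclopropane fused across C-2/C-3 of 4,6,7-trimethoxy-2-phenylbenzofuran. The pyran ring (O-1′, C-2′, C-3′, C-4′, C-4a′, C-8a′) grows out of the furan ring (O-1′, C-2′, C-4′, C-4a′, C-8a′) by uptake of the CBr2 carbon as C-3′.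
3. Enabling features: the endo C–Br bond stands anti to the cyclopropane bond C-2′–C-4′, which is flanked by O-1′/phenyl and by the trimethoxy arene, so ionisation opens it to an aromatic pyrylium ion electrophilic at C-4′. In the ten-membered ring the E-1(10)- and E-4-alkenes lie crossed with C-10 facing C-5, so attack at C-1 closes rings A and B and leaves a tertiary C-4 cation for water.
4. Germacrene A from (R)-limonene oxide: periodate cleavage gives C-5 to C-10 with C-7 in place; Wittig and Horner–Wadsworth–Emmons olefination, reduction, bromination and nickel-mediated allyl–allyl closure of C-2–C-3 follow.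
5. Benzofuran from 1,2,3,5-tetramethoxybenzene (formylation, ortho-demethylation, O-benzylation, base-induced ring closure). Ring order: arene (bought), furan, cyclopropane, then pyran together with rings A and B.

Key step: step 12

Assumption: the target is read from its SMILES as (1S,4R,5R,7R,10S,4′S) in eudesmane/flavene numbering, and (4R)-limonene 1,2-oxide (cis/trans mixture) and 1,2,3,5-tetramethoxybenzene are taken as commercial.

## Route

Step 1
Reactants: 1 (4R)-limonene 1,2-oxide (cis/trans mixture)
Product: 3 (3R)-6-oxo-3-(prop-1-en-2-yl)heptanal, via limonene-1,2-diol 2 (not isolated)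
Conditions: H5IO6 (1.1 equiv), THF/H2O, 0 °C to 23 °C
Reagents that add atoms: water, SMILES O
Why: Acid-catalysed opening of the epoxide by water and Malaprade glycol cleavage of the diol break the ring between the two oxygenated carbons; the isopropenyl-bearing stereocenter is not involved and the 1,1-disubstituted alkene does not react with periodate.

Step 2
Reactants: 3 (3R)-6-oxo-3-(prop-1-en-2-yl)heptanal
Product: 4 ethyl (2E,5R)-2-methyl-8-oxo-5-(prop-1-en-2-yl)non-2-enoate
Conditions: Ph3P=C(CH3)CO2Et (1.05 equiv), CH2Cl2, 0 °C to 23 °C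
Reagents that add atoms: ethyl 2-(triphenylphosphoranylidene)propanoate, SMILES CCOC(=O)C(C)=P(c1ccccc1)(c1ccccc1)c1ccccc1
Why: Wittig olefination with the stabilised ylide reacts only with the aldehyde (the methyl ketone is inert at 23 °C) and gives the E-trisubstituted enoate that becomes the C-4/C-5 alkene.

Step 3
Reactants: 4 ethyl (2E,5R)-2-methyl-8-oxo-5-(prop-1-en-2-yl)non-2-enoate
Product: 5 diethyl (2E,5R,8E)-2,8-dimethyl-5-(prop-1-en-2-yl)deca-2,8-dienedioate
Conditions: (EtO)2P(O)CH2CO2Et, NaH, THF, 0 °C to 66 °C; chromatography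
Reagents that add atoms: triethyl phosphonoacetate, SMILES CCOC(=O)CP(=O)(OCC)OCC
Why: Horner–Wadsworth–Emmons olefination of the methyl ketone should give mainly the E-β-methyl enoate (chain trans to the ester) that becomes the C-1/C-10 alkene; the minor Z isomer is to be removed by chromatography.

Step 4
Reactants: 5 diethyl (2E,5R,8E)-2,8-dimethyl-5-(prop-1-en-2-yl)deca-2,8-dienedioate
Product: 6 (2E,5R,8E)-2,8-dimethyl-5-(prop-1-en-2-yl)deca-2,8-diene-1,10-diol
Conditions: DIBAL-H (4.5 equiv), CH2Cl2, −78 °C; Rochelle salt work-up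
Reagents that add atoms: none
Why: DIBAL-H reduces both conjugated esters by 1,2-hydride delivery to the allylic alcohols without touching the alkenes or their geometry.

Step 5
Reactants: 6 (2E,5R,8E)-2,8-dimethyl-5-(prop-1-en-2-yl)deca-2,8-diene-1,10-diol
Product: 7 (2E,5R,8E)-1,10-dibromo-2,8-dimethyl-5-(prop-1-en-2-yl)deca-2,8-diene
Conditions: CBr4, PPh3, CH2Cl2, −20 °C to 0 °C
Reagents that add atoms: carbon tetrabromide, SMILES BrC(Br)(Br)Br
Why: Appel bromination converts both primary allylic alcohols into bromides by SN2 displacement of the oxyphosphonium group, without allylic transposition at low temperature.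

Step 6
Reactants: 7 (2E,5R,8E)-1,10-dibromo-2,8-dimethyl-5-(prop-1-en-2-yl)deca-2,8-diene
Product: 8 (+)-germacrene A [(1E,5E,8R)-1,5-dimethyl-8-(prop-1-en-2-yl)cyclodeca-1,5-diene]
Conditions: Ni(CO)4 (4 equiv), N-methylpyrrolidone, 50 °C, slow addition of 7 (high dilution)
Reagents that add atoms: none
Why: Zerovalent nickel inserts into both allylic C–Br bonds and the bis(π-allyl)nickel unit couples reductively at its two primary ends (the nickel-mediated allyl–allyl macrocyclisation known for ten- and eleven-membered terpene 1,5-dienes), closing C-2–C-3 of the ten-membered ring; no stereocenter is formed and the E geometry of the syn π-allyl termini should be kept.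

Step 7
Reactants: 9 1,2,3,5-tetramethoxybenzene
Product: 10 2,3,4,6-tetramethoxybenzaldehyde
Conditions: n-BuLi, TMEDA, THF, 0 °C; DMF; H2O
Reagents that add atoms: N,N-dimethylformamide, SMILES CN(C)C=O
Why: Directed ortho-lithiation at the position flanked by two methoxy groups followed by formylation with DMF gives one aldehyde, since both free ring positions are equivalent.

Step 8
Reactants: 10 2,3,4,6-tetramethoxybenzaldehyde
Product: 11 2-hydroxy-3,4,6-trimethoxybenzaldehyde
Conditions: BCl3 (1.1 equiv), CH2Cl2, −78 °C to 0 °C; H2O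
Reagents that add atoms: none
Why: BCl3 chelates the aldehyde oxygen and cleaves only an ortho methyl ether, preferring the one at C-2 that is pushed out of plane by the neighbouring 3-methoxy group (chelation-controlled mono-demethylation).

Step 9
Reactants: 11 2-hydroxy-3,4,6-trimethoxybenzaldehyde
Product: 12 2-(benzyloxy)-3,4,6-trimethoxybenzaldehyde
Conditions: BnBr, K2CO3, DMF, 60 °C
Reagents that add atoms: benzyl bromide, SMILES BrCc1ccccc1
Why: Williamson etherification of the phenol installs the benzyl group whose benzylic carbon becomes C-2 of the benzofuran.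

Step 10
Reactants: 12 2-(benzyloxy)-3,4,6-trimethoxybenzaldehyde
Product: 14 4,6,7-trimethoxy-2-phenyl-1-benzofuran, via 2,3-dihydrobenzofuran-3-ol 13 (not isolated)
Conditions: phosphazene base P4-t-Bu (0.2 equiv), benzene, 80 °C; then p-TsOH·H2O (0.1 equiv), 23 °C
Reagents that add atoms: none
Why: The phosphazene base deprotonates the benzylic ether carbon, the carbanion adds to the neighbouring aldehyde (5-exo-trig closure of the furan ring) and acid-catalysed loss of water aromatises the ring to the 2-phenylbenzofuran.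

Step 11
Reactants: 14 4,6,7-trimethoxy-2-phenyl-1-benzofuran
Product: 15 rac-1,1-dibromo-3,4,6-trimethoxy-1a-phenyl-1a,6b-dihydro-1H-cyclopropa[b][1]benzofuran (cis-fused)
Conditions: CHBr3, KOtBu, pentane/toluene, −30 °C to −10 °C; cold work-up, crude product kept below −20 °C and used at once
Reagents that add atoms: bromoform, SMILES BrC(Br)Br
Why: Dibromocarbene (α-elimination from bromoform) adds in a [2+1] cycloaddition to the electron-rich, enol-ether-like C-2/C-3 bond of the benzofuran, necessarily cis; the cyclopropane is racemic, and its two stereocenters become sp2 again in step 12.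

Step 12
Reactants: 15 rac-1,1-dibromo-3,4,6-trimethoxy-1a-phenyl-1a,6b-dihydro-1H-cyclopropa[b][1]benzofuran; 8 (+)-germacrene A
Product: 17 (1S,4R,5R,7R,10S)-1-[(4R)-3-bromo-5,7,8-trimethoxy-2-phenyl-4H-chromen-4-yl]eudesm-11-en-4-ol, via 3-bromo-5,7,8-trimethoxyflavylium tetrafluoroborate 16 (not isolated)
Conditions: 15 (1.3 equiv), AgBF4 (1.25 equiv), NaHCO3 (3 equiv), CH2Cl2/MeNO2, −40 °C, 15 min; then 8 (1.0 equiv), H2O (3 equiv), −40 °C to 0 °C
Reagents that add atoms: water, SMILES O
Why: Proposed new method: AgBF4 abstracts the endo bromide of 15 while the cyclopropane bond between the O-1′/phenyl-bearing carbon and the benzylic carbon opens in a disrotatory cyclopropyl-to-allyl electrocyclic reaction, so the furan ring takes up the former carbene carbon as C-3′ and becomes the pyrylium ring of 16; its C-4′ then attacks C-1 of the 1(10)-alkene of 8, C-10 is captured transannularly by C-5 of the 4-alkene and water adds to the tertiary C-4 cation. The closest known reactions are the thermal or silver-assisted ring expansion of dihalocarbene adducts of benzofurans and cyclic enol ethers, the addition of π-nucleophiles to C-4 of flavylium ions, and the proton-, halonium- and epoxide-induced transannular cyclisation of germacrenes to eudesman-4-ols. The pyran ring is closed by ring expansion (electrocyclic opening, no new ring-closing bond), and rings A and B are closed together by the C-5–C-10 bond, 6-exo with respect to ring A and 6-endo with respect to ring B. C-1, C-10, C-5 and C-4 are controlled by the crossed chair–chair conformer of 8, fixed by the equatorial isopropenyl group at C-7, in which anti addition across both E-alkenes gives the 1β-substituent, 10β-methyl, 5α-H and 4α-OH. C-4′ is controlled by an open transition state in which 4′-H lies between C-2 and C-10, the A ring with its peri 5′-methoxy group points outward between C-2 and H-1 and the bromine-bearing C-3′ lies between H-1 and C-10, which should lead to the configuration of 17. The step needs attack at C-1 and not at the isopropenyl group, at C-4′ and not at C-2′ of 16, and by the carbon electrophile instead of a proton; the mutual assistance of the two ring alkenes, the phenyl group at C-2′ together with the activating 3′-bromine, and the bicarbonate buffer are meant to secure these.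

Step 13
Reactants: 17 (1S,4R,5R,7R,10S)-1-[(4R)-3-bromo-5,7,8-trimethoxy-2-phenyl-4H-chromen-4-yl]eudesm-11-en-4-ol
Product: 18 (1S,4R,5R,7R,10S)-1-[(4S)-5,7,8-trimethoxy-2-phenyl-4H-chromen-4-yl]eudesm-11-en-4-ol
Conditions: Pd(PPh3)4 (5 mol %), n-Bu3SnH (1.5 equiv), THF, 23 °C
Reagents that add atoms: none
Why: Palladium-catalysed hydrodebromination (oxidative addition of zerovalent palladium into the vinyl C–Br bond, hydride transfer from tin, reductive elimination) replaces bromine by hydrogen without moving the C-2′/C-3′ double bond; no stereocenter is touched, and the descriptor at C-4′ changes from R to S only because the priorities change.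

## Compound list

1 | (4R)-limonene 1,2-oxide, cis/trans mixture at the epoxide | CC(=C)[C@@H]1CCC2(C)OC2C1 | starting material
2 | (4R)-1-methyl-4-(prop-1-en-2-yl)cyclohexane-1,2-diol (limonene-1,2-diol, diastereomer mixture) | CC(=C)[C@@H]1CCC(C)(O)C(O)C1 | intermediate
3 | (3R)-6-oxo-3-(prop-1-en-2-yl)heptanal | O=CC[C@@H](CCC(C)=O)C(C)=C | intermediate
4 | ethyl (2E,5R)-2-methyl-8-oxo-5-(prop-1-en-2-yl)non-2-enoate | CCOC(=O)/C(C)=C/C[C@@H](CCC(C)=O)C(C)=C | intermediate
5 | diethyl (2E,5R,8E)-2,8-dimethyl-5-(prop-1-en-2-yl)deca-2,8-dienedioate | CCOC(=O)/C=C(\C)CC[C@H](C/C=C(\C)C(=O)OCC)C(C)=C | intermediate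
6 | (2E,5R,8E)-2,8-dimethyl-5-(prop-1-en-2-yl)deca-2,8-diene-1,10-diol | OC/C=C(\C)CC[C@H](C/C=C(\C)CO)C(C)=C | intermediate
7 | (2E,5R,8E)-1,10-dibromo-2,8-dimethyl-5-(prop-1-en-2-yl)deca-2,8-diene | BrC/C=C(\C)CC[C@H](C/C=C(\C)CBr)C(C)=C | intermediate
8 | (+)-germacrene A, (1E,5E,8R)-1,5-dimethyl-8-(prop-1-en-2-yl)cyclodeca-1,5-diene | C/C1=C\CC/C(C)=C/C[C@H](C(C)=C)CC1 | intermediate
9 | 1,2,3,5-tetramethoxybenzene | COc1cc(OC)c(OC)c(OC)c1 | starting material
10 | 2,3,4,6-tetramethoxybenzaldehyde | O=Cc1c(OC)cc(OC)c(OC)c1OC | intermediate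
11 | 2-hydroxy-3,4,6-trimethoxybenzaldehyde | O=Cc1c(OC)cc(OC)c(OC)c1O | intermediate
12 | 2-(benzyloxy)-3,4,6-trimethoxybenzaldehyde | O=Cc1c(OC)cc(OC)c(OC)c1OCc1ccccc1 | intermediate
13 | 4,6,7-trimethoxy-2-phenyl-2,3-dihydro-1-benzofuran-3-ol (racemic, cis/trans mixture) | OC1c2c(OC)cc(OC)c(OC)c2OC1c1ccccc1 | intermediate
14 | 4,6,7-trimethoxy-2-phenyl-1-benzofuran | COc1cc(OC)c2cc(-c3ccccc3)oc2c1OC | intermediate
15 | rac-1,1-dibromo-3,4,6-trimethoxy-1a-phenyl-1a,6b-dihydro-1H-cyclopropa[b][1]benzofuran (cis-fused, racemic) | COc1cc(OC)c2c(c1OC)OC1(c3ccccc3)C2C1(Br)Br | intermediate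
16 | 3-bromo-5,7,8-trimethoxy-2-phenylchromenylium (3-bromo-5,7,8-trimethoxyflavylium) tetrafluoroborate | COc1cc(OC)c2cc(Br)c(-c3ccccc3)[o+]c2c1OC.F[B-](F)(F)F | intermediate
17 | (1S,4R,5R,7R,10S)-1-[(4R)-3-bromo-5,7,8-trimethoxy-2-phenyl-4H-chromen-4-yl]eudesm-11-en-4-ol (1β-chromenyl, 4α-OH, 5α-H, 10β-Me, 7β-isopropenyl) | C=C(C)[C@@H]1CC[C@]2(C)[C@@H](C1)[C@](C)(O)CC[C@H]2[C@H]1C(Br)=C(c2ccccc2)Oc2c(OC)c(OC)cc(OC)c21 | intermediate
18 | (1S,4R,5R,7R,10S)-1-[(4S)-5,7,8-trimethoxy-2-phenyl-4H-chromen-4-yl]eudesm-11-en-4-ol | C=C(C)[C@@H]1CC[C@]2(C)[C@@H](C1)[C@](C)(O)CC[C@H]2[C@H]1C=C(c2ccccc2)Oc2c(OC)c(OC)cc(OC)c21 | target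

## Step count and risks

Total step count: 13. Longest linear sequence: 8 steps (steps 1 to 6, 12 and 13).

Steps most likely to fail:

1. Step 12 (Proposed new method). The donor-stabilised pyrylium ion may add to C-1 of 8 too slowly, so that acid-induced cyclisation of 8 to selinenes and hydration of the pyrylium ion take over, and the two faces of C-4′ may be poorly told apart. The fallback uses known reactions only, sets out from 8 and 11 and returns at 18. Compound 8 is epoxidised at the 1(10)-alkene (mCPBA, NaHCO3, CH2Cl2, −20 °C) to 1β,10α-epoxygermacra-4,11-diene F1, which cyclises transannularly in wet acetone with a trace of TsOH to selin-11-ene-1β,4α-diol F2. Dess–Martin oxidation of the secondary alcohol gives 4α-hydroxyselin-11-en-1-one F3. Wittig reaction with Ph3P=CHOMe gives the enol ether 1-(methoxymethylidene)selin-11-en-4α-ol F4, and hydrolysis (aqueous HCl, THF) with equilibration (K2CO3, MeOH) gives the equatorial 4α-hydroxyselin-11-ene-1β-carbaldehyde F5. Aldol condensation with acetophenone (LiHMDS, then MsCl/Et3N) gives (E)-3-(4α-hydroxyselin-11-en-1β-yl)-1-phenylprop-2-en-1-one F6. In parallel 11 is decarbonylated (RhCl(PPh3)3, toluene, 110 °C) to 2,3,5-trimethoxyphenol F7. Friedel–Crafts conjugate addition of F7 to F6 and cyclodehydration (Sc(OTf)3, CH2Cl2, 23 °C) close the 4H-chromene and should give 18, with separation of the C-4′ epimers if needed.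

2. Step 6. The π-allylnickel intermediates may lose E geometry, and head-to-tail coupling (six-membered elemene-type ring) or intermolecular coupling may compete with closure of the ten-membered ring. The fallback sets out from 7 and returns at 8. Statistical mono-substitution of 7 with PhSNa (1 equiv, THF/EtOH, 0 °C) gives the two regioisomeric bromo sulfides, {[(2E,5R,8E)-10-bromo-2,8-dimethyl-5-(prop-1-en-2-yl)deca-2,8-dien-1-yl]sulfanyl}benzene F8 and {[(2E,6R,8E)-10-bromo-3,9-dimethyl-6-(prop-1-en-2-yl)deca-2,8-dien-1-yl]sulfanyl}benzene F9, which need not be separated. Deprotonation next to sulfur (n-BuLi, DABCO, THF, −78 °C, high dilution) and intramolecular SN2 alkylation at the allylic bromide close the same C-2–C-3 bond from either isomer and give (7R)-3-(phenylsulfanyl)germacra-1(10),4,11-triene F10 and (7R)-2-(phenylsulfanyl)germacra-1(10),4,11-triene F11. Reductive C–S cleavage (Li, EtNH2, −78 °C) converges both on 8 with the alkene geometry set by the olefinations.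

3. Step 11. The dibromocyclopropane may ionise and ring-expand during its formation or work-up, so that the ring expansion escapes control, and the carbene may attack the electron-rich arene. The fallback sets out from 11 and returns at 18. Acid condensation of 11 with acetophenone (HBF4·OEt2, AcOH/Ac2O, 23 °C) gives 5,7,8-trimethoxy-2-phenylchromenylium tetrafluoroborate F12 by the classical salicylaldehyde route. F12 then takes the place of the pyrylium ion in step 12 (NaHCO3, H2O, CH2Cl2/MeNO2, no silver salt) with 8 and should give 18 directly, so that step 13 is not needed.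

## Further compounds

F1 | step 12 | (7R)-1β,10α-epoxygermacra-4E,11-diene | C=C(C)[C@@H]1CC[C@@]2(C)O[C@@H]2CC/C(C)=C/C1
F2 | step 12 | selin-11-ene-1β,4α-diol | C=C(C)[C@@H]1CC[C@]2(C)[C@@H](C1)[C@](C)(O)CC[C@H]2O
F3 | step 12 | 4α-hydroxyselin-11-en-1-one | C=C(C)[C@@H]1CC[C@]2(C)[C@@H](C1)[C@](C)(O)CCC2=O
F4 | step 12 | 1-(methoxymethylidene)selin-11-en-4α-ol (E/Z mixture) | C=C(C)[C@@H]1CC[C@]2(C)[C@@H](C1)[C@](C)(O)CCC2=COC
F5 | step 12 | 4α-hydroxyselin-11-ene-1β-carbaldehyde | C=C(C)[C@@H]1CC[C@]2(C)[C@@H](C1)[C@](C)(O)CC[C@H]2C=O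
F6 | step 12 | (E)-3-(4α-hydroxyselin-11-en-1β-yl)-1-phenylprop-2-en-1-one | C=C(C)[C@@H]1CC[C@]2(C)[C@@H](C1)[C@](C)(O)CC[C@H]2/C=C/C(=O)c1ccccc1
F7 | step 12 | 2,3,5-trimethoxyphenol | COc1cc(O)c(OC)c(OC)c1
F8 | step 6 | {[(2E,5R,8E)-10-bromo-2,8-dimethyl-5-(prop-1-en-2-yl)deca-2,8-dien-1-yl]sulfanyl}benzene | BrC/C=C(\C)CC[C@H](C/C=C(\C)CSc1ccccc1)C(C)=C
F9 | step 6 | {[(2E,6R,8E)-10-bromo-3,9-dimethyl-6-(prop-1-en-2-yl)deca-2,8-dien-1-yl]sulfanyl}benzene | c1ccccc1SC/C=C(\C)CC[C@H](C/C=C(\C)CBr)C(C)=C
F10 | step 6 | (7R)-3-(phenylsulfanyl)germacra-1(10)E,4E,11-triene (epimer mixture at C-3) | C/C1=C\CC(Sc2ccccc2)/C(C)=C/C[C@H](C(C)=C)CC1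
F11 | step 6 | (7R)-2-(phenylsulfanyl)germacra-1(10)E,4E,11-triene (epimer mixture at C-2) | C/C1=C\C(Sc2ccccc2)C/C(C)=C/C[C@H](C(C)=C)CC1
F12 | step 11 | 5,7,8-trimethoxy-2-phenylchromenylium tetrafluoroborate | COc1cc(OC)c2ccc(-c3ccccc3)[o+]c2c1OC.F[B-](F)(F)F
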